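**Plan**

1. Numbering: naphthoquinone C1(=O) beside C2–OMe; ring A = quinone ring, ring B = C4a/C5–C8/C8a, ring C = the trimethoxyphenyl group on C8.
2. Enabling feature: C8 sits between ring C and C8a like a diaryl ketone carbon, C5–H on C4a is what an aryl-bound alkyne carbon becomes after deacylation, and C6/C7 carry the two methyl groups of 2-butyne.
3. Cuts: quinone to a 1-naphthol 4-methyl ether (oxidation level only); C7–C8 and C5–C6 together ([4+2] of a benzopyrylium with 2-butyne); C8–ring C (aryl Grignard plus aldehyde); aryl–alkyne bond (Sonogashira).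
4. Forward: ring A comes ready-made from o-vanillin, ring C is joined by carbonyl addition, ring B is closed last, then ring A is oxidised.
5. The o-vanillin phenol (future C1 oxygen) is carried as an isopropyl ether so that it alone can be unmasked; ring C is itself a 1,2,4-trimethoxyarene and would compete in a direct oxidative demethylation of a hexamethyl ether.
6. Stereochemistry: none to set; the only stereocentre on the way (a carbinol) is racemic and is oxidised away.

Key step: step 8

Assumption: the target SMILES assigns no configuration to the hindered C8–ring C axis, so the compound is made without control of that axis (racemic if the axis proves stable).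

**Route**

Step 1
Reactants: 1 o-vanillin (2-hydroxy-3-methoxybenzaldehyde)
Product: 2 5-bromo-2-hydroxy-3-methoxybenzaldehyde
Conditions: Br2, NaOAc, AcOH, rt
Reagents that add atoms: bromine, BrBr
Why: Electrophilic aromatic bromination should go to C5, the only free position para to the phenol, since both ortho positions are occupied.

Step 2
Reactants: 2 5-bromo-2-hydroxy-3-methoxybenzaldehyde
Product: 3 2-hydroxy-3,5-dimethoxybenzaldehyde
Conditions: NaOMe, CuBr (cat.), MeOH–DMF, 110 °C; then aq. HCl
Reagents that add atoms: sodium methoxide, C[O-].[Na+]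
Why: Ullmann-type copper-catalysed methoxylation of the aryl bromide, the reaction type that turns 5-bromovanillin into syringaldehyde, should tolerate the phenoxide and the aldehyde.

Step 3
Reactants: 3 2-hydroxy-3,5-dimethoxybenzaldehyde
Product: 4 2-isopropoxy-3,5-dimethoxybenzaldehyde
Conditions: 2-bromopropane, K2CO3, DMF, 60 °C
Reagents that add atoms: 2-bromopropane, CC(C)Br
Why: Williamson etherification of the phenoxide gives a secondary alkyl ether that is stable to base, organometallics and mild acid but is later cleavable in the presence of methyl ethers.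

Step 4
Reactants: 4 2-isopropoxy-3,5-dimethoxybenzaldehyde
Product: 5 2-bromo-6-isopropoxy-3,5-dimethoxybenzaldehyde
Conditions: NBS, MeCN, 0 °C to rt
Reagents that add atoms: N-bromosuccinimide, O=C1CCC(=O)N1Br
Why: Electrophilic aromatic bromination should choose C6 (para to the 3-OMe, ortho to the 5-OMe) over C4, which is squeezed between two methoxy groups, as 3,5-dimethoxybenzaldehyde brominates next to its formyl group.

Step 5
Reactants: 5 2-bromo-6-isopropoxy-3,5-dimethoxybenzaldehyde; 6 phenylacetylene
Product: 7 2-isopropoxy-3,5-dimethoxy-6-(phenylethynyl)benzaldehyde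
Conditions: PdCl2(PPh3)2 (cat.), CuI (cat.), Et3N, THF, 65 °C
Reagents that add atoms: none
Why: Sonogashira coupling, in which the ortho formyl group assists oxidative addition of zerovalent palladium into the otherwise electron-rich C–Br bond, is the standard entry to ortho-alkynylbenzaldehydes.

Step 6
Reactants: 7 2-isopropoxy-3,5-dimethoxy-6-(phenylethynyl)benzaldehyde; 8 1-bromo-2,4,5-trimethoxybenzene
Product: 10 racemic [2-isopropoxy-3,5-dimethoxy-6-(phenylethynyl)phenyl](2,4,5-trimethoxyphenyl)methanol, via 2,4,5-trimethoxyphenylmagnesium bromide 9 (not isolated)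
Conditions: 8, Mg, I2 (cat.), THF, reflux; then 7, THF, 0 °C to rt; sat. aq. NH4Cl
Reagents that add atoms: none
Why: Grignard formation and 1,2-addition to the aldehyde joins ring C to the future C8 without any hindered aryl–aryl coupling; the new carbinol centre forms as the racemate and is removed in step 7.

Step 7
Reactants: 10 racemic [2-isopropoxy-3,5-dimethoxy-6-(phenylethynyl)phenyl](2,4,5-trimethoxyphenyl)methanol
Product: 11 [2-isopropoxy-3,5-dimethoxy-6-(phenylethynyl)phenyl](2,4,5-trimethoxyphenyl)methanone
Conditions: MnO2 (activated, excess), CH2Cl2, rt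
Reagents that add atoms: none
Why: MnO2 oxidation of a doubly benzylic alcohol to the diaryl ketone is mild, neutral and leaves the alkyne and the ethers untouched.

Step 8
Reactants: 11 [2-isopropoxy-3,5-dimethoxy-6-(phenylethynyl)phenyl](2,4,5-trimethoxyphenyl)methanone; 12 2-butyne
Product: 15 1-isopropoxy-2,4-dimethoxy-6,7-dimethyl-8-(2,4,5-trimethoxyphenyl)naphthalene (target numbering), via 2-benzopyrylium difluoroacetate 13 (not isolated), via oxygen-bridged cycloadduct 14 (not isolated)
Conditions: Cu(OTf)2 (10 mol %), CF2HCO2H (1 equiv), 2-butyne (excess), (CH2Cl)2, 100 °C, sealed tube; aq. NaHCO3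
Reagents that add atoms: none
Why: Cu(OTf)2 activates the alkyne of 11 and the ketone oxygen closes on the phenyl-bearing alkyne carbon (6-endo-dig) to give, after protonation of the C–Cu bond by CF2HCO2H, the 1-aryl-3-phenyl-2-benzopyrylium 13. This cation acts as an electron-poor 2-oxadiene across its C1 and C4 (target C8 and C5) and takes up 2-butyne in an intermolecular [4+2] cycloaddition that closes ring B by forming C7–C8 and C5–C6 and gives the oxygen-bridged oxocarbenium 14. Difluoroacetate then adds to the PhC=O+ carbon, the C–O bond at the aryl-bearing bridgehead breaks and the benzoyl unit leaves as a mixed anhydride (benzoic acid after work-up), so ring B aromatises with hydrogen on C5. The closest known reaction type is the Asao–Yamamoto benzannulation of ortho-alkynylaryl aldehydes and ketones with alkynes in its copper/Brønsted-acid deacylative form; no stereocentre is created. The step needs 6-endo rather than 5-exo oxycyclisation, which the charge-stabilising phenyl group on the distal alkyne carbon secures, and loss rather than retention of the acyl group, which the copper/acid pair provides; symmetrical 2-butyne leaves no orientation question.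

Step 9
Reactants: 15 1-isopropoxy-2,4-dimethoxy-6,7-dimethyl-8-(2,4,5-trimethoxyphenyl)naphthalene
Product: 16 2,4-dimethoxy-6,7-dimethyl-8-(2,4,5-trimethoxyphenyl)naphthalen-1-ol
Conditions: BCl3, CH2Cl2, −78 to 0 °C; then H2O
Reagents that add atoms: none
Why: Lewis-acid ether cleavage with BCl3 removes a secondary isopropyl aryl ether much faster than primary methyl ethers when no carbonyl group is present to direct demethylation, so only the C1 oxygen should be unmasked.

Step 10
Reactants: 16 2,4-dimethoxy-6,7-dimethyl-8-(2,4,5-trimethoxyphenyl)naphthalen-1-ol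
Product: 17 2-methoxy-6,7-dimethyl-8-(2,4,5-trimethoxyphenyl)naphthalene-1,4-dione (target)
Conditions: PhI(OAc)2, MeCN–H2O, 0 °C
Reagents that add atoms: water, O
Why: Hypervalent-iodine oxidation of a para-methoxyphenol to the para-quinone (water adds at C4 and methanol is lost) runs at a potential far below that needed to attack the methyl ethers of ring C, so the C2 methoxy group and ring C should remain intact.

**Compound list**

1 | o-vanillin (2-hydroxy-3-methoxybenzaldehyde) | COc1cccc(C=O)c1O | starting material
2 | 5-bromo-2-hydroxy-3-methoxybenzaldehyde | COc1cc(Br)cc(C=O)c1O | intermediate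
3 | 2-hydroxy-3,5-dimethoxybenzaldehyde | COc1cc(OC)c(O)c(C=O)c1 | intermediate
4 | 2-isopropoxy-3,5-dimethoxybenzaldehyde | COc1cc(OC)c(OC(C)C)c(C=O)c1 | intermediate
5 | 2-bromo-6-isopropoxy-3,5-dimethoxybenzaldehyde | COc1cc(OC)c(OC(C)C)c(C=O)c1Br | intermediate
6 | phenylacetylene | C#Cc1ccccc1 | starting material
7 | 2-isopropoxy-3,5-dimethoxy-6-(phenylethynyl)benzaldehyde | COc1cc(OC)c(OC(C)C)c(C=O)c1C#Cc1ccccc1 | intermediate
8 | 1-bromo-2,4,5-trimethoxybenzene | COc1cc(OC)c(Br)cc1OC | starting material
9 | (2,4,5-trimethoxyphenyl)magnesium bromide (not isolated) | COc1cc(OC)c([Mg]Br)cc1OC | intermediate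
10 | racemic [2-isopropoxy-3,5-dimethoxy-6-(phenylethynyl)phenyl](2,4,5-trimethoxyphenyl)methanol | COc1cc(OC)c(OC(C)C)c(C(O)c2cc(OC)c(OC)cc2OC)c1C#Cc1ccccc1 | intermediate
11 | [2-isopropoxy-3,5-dimethoxy-6-(phenylethynyl)phenyl](2,4,5-trimethoxyphenyl)methanone | COc1cc(OC)c(OC(C)C)c(C(=O)c2cc(OC)c(OC)cc2OC)c1C#Cc1ccccc1 | intermediate
12 | 2-butyne | CC#CC | starting material
13 | 8-isopropoxy-5,7-dimethoxy-3-phenyl-1-(2,4,5-trimethoxyphenyl)-2-benzopyrylium difluoroacetate (not isolated) | COc1cc(OC)c2cc(-c3ccccc3)[o+]c(-c3cc(OC)c(OC)cc3OC)c2c1OC(C)C.[O-]C(=O)C(F)F | intermediate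
14 | oxygen-bridged cycloadduct: 6,7-dimethyl-5,8-dihydronaphthalene whose C8 (aryl-bearing) and C5 are bridged by –O+=C(Ph)–, difluoroacetate salt (not isolated) | COc1cc(OC)c2c(c1OC(C)C)C1(c3cc(OC)c(OC)cc3OC)[O+]=C(c3ccccc3)C2C(C)=C1C.[O-]C(=O)C(F)F | intermediate
15 | 1-isopropoxy-2,4-dimethoxy-6,7-dimethyl-8-(2,4,5-trimethoxyphenyl)naphthalene | COc1cc(OC)c2cc(C)c(C)c(-c3cc(OC)c(OC)cc3OC)c2c1OC(C)C | intermediate
16 | 2,4-dimethoxy-6,7-dimethyl-8-(2,4,5-trimethoxyphenyl)naphthalen-1-ol | COc1cc(OC)c2cc(C)c(C)c(-c3cc(OC)c(OC)cc3OC)c2c1O | intermediate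
17 | 2-methoxy-6,7-dimethyl-8-(2,4,5-trimethoxyphenyl)naphthalene-1,4-dione | COC1=CC(=O)c2cc(C)c(C)c(-c3cc(OC)c(OC)cc3OC)c2C1=O | target

**Step count**

Total steps: 10. Longest linear sequence: 10 steps, from 1 to 17; compounds 6, 8 and 12 are commercial and enter directly.

**Steps most likely to fail**

Step 8. The donor-laden, crowded benzopyrylium may be too stabilised and too hindered at its aryl-bearing carbon to be intercepted by volatile 2-butyne, so that 5-exo closure, hydration or decomposition take over. Fallback, setting out from 11: the two stages are separated. HBF4·OEt2 in CH2Cl2 should cyclise 11 to the isolable salt 8-isopropoxy-5,7-dimethoxy-3-phenyl-1-(2,4,5-trimethoxyphenyl)-2-benzopyrylium tetrafluoroborate F1. This salt is then heated in MeCN with 2-methoxybut-2-ene, a far more nucleophilic two-carbon partner whose two olefinic carbons both carry methyl. Inverse-electron-demand [4+2] addition across the same two pyrylium carbons, followed by loss of methanol and of benzoic acid, should give 15, where the route is rejoined. This is the known reaction type of 2-benzopyrylium salts with enol ethers.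

Step 9. Boron chelated between the C1 and C2 oxygens may also cleave a methyl ether, or the peri-shielded isopropyl ether may react sluggishly. Fallback, setting out from 15: direct oxidative dealkylation with (NH4)2Ce(NO3)6 (about 2 equiv, MeCN–H2O, 0 °C, inverse addition) removes the para-related isopropyl and methyl groups on C1 and C4 and gives 17 directly, where the route ends. It relies on the trioxygenated naphthalene ring being oxidised more easily than ring C. No new compound arises on this path (entry F0).

Step 5. Oxidative addition into the doubly ortho-substituted, electron-rich C–Br bond may be slow enough for copper-mediated homocoupling of 6 to outrun cross-coupling. Fallback, setting out from 4: iodination in place of bromination (N-iodosuccinimide, CF3CO2H cat., MeCN) should give 2-iodo-6-isopropoxy-3,5-dimethoxybenzaldehyde F2. Its C–I bond should couple with 6 at room temperature under PdCl2(PPh3)2/CuI/Et3N, rejoining the route at 7.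

**Further compounds**

F1 | step 8 | 8-isopropoxy-5,7-dimethoxy-3-phenyl-1-(2,4,5-trimethoxyphenyl)-2-benzopyrylium tetrafluoroborate | COc1cc(OC)c2cc(-c3ccccc3)[o+]c(-c3cc(OC)c(OC)cc3OC)c2c1OC(C)C.F[B-](F)(F)F
F0 | step 9 | none | none
F2 | step 5 | 2-iodo-6-isopropoxy-3,5-dimethoxybenzaldehyde | COc1cc(OC)c(OC(C)C)c(C=O)c1I
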